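Substrate, catalyst intermediate C and product together hold the charge: Monday's last reading sums to 99.4 %. With intermediate C at 3.3 % in that reading, the substrate curve is nearly enough to name the leader.

common to all: substrate 0.13 M; reagent 0.137 M; impurity 0.99 mM
- Wednesday's: free catalyst 6.3 mM; run made earlier
- Sunday's: free catalyst 14 mM; run made earlier
- Monday's: free catalyst 24 mM; run made earlier
- east: free catalyst 9.0 mM; time 6.0 min
- west: free catalyst 22 mM; time 6.0 min

- Wednesday's (time / min: catalyst intermediate C / %, substrate / %, product / %): 0.417: 1.6, 98.3, 0; 1.00: 0.8, 97.0, 2.5; 2.00: 1.4, 92.3, 6.4; 3.00: 2.2, 89.3, 10.1; 4.00: 1.2, 85.2, 13.7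
- Sunday's (time / min: catalyst intermediate C / %, substrate / %, product / %): 0.833: 2.9, 93.8, 4.5; 1.50: 2.3, 87.3, 9.9; 2.50: 2.5, 78.1, 19.3; 3.00: 3.1, 75.7, 22.5; 4.00: 1.7, 67.4, 30.6
- Monday's (time / min: catalyst intermediate C / %, substrate / %, product / %): 0.333: 2.3, 96.3, 0.9; 0.667: 4.9, 90.9, 4.2; 1.33: 4.7, 80.3, 14.3; 2.00: 4.5, 71.2, 24.7; 4.00: 3.3, 48.2, 47.9

(standard deviation of a reading: 0.5 percentage points)

- which of these there is most of at the end, counted by the substrate in it, east (substrate / product / catalyst intermediate C)
- which of these there is most of at the end, counted by the substrate in it, west (substrate / product / catalyst intermediate C)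
- final amount of the leader among these, as a percentage of the substrate charged, in east
- final amount of the leader among these, as a percentage of the substrate charged, in west

Each run's last substrate reading gives a mean first-order rate, 0.0400 min⁻¹ on Wednesday, 0.0986 min⁻¹ on Sunday and 0.182 min⁻¹ on Monday. A first guess divides this by the catalyst charged. That fails, giving 6.36 M⁻¹ min⁻¹ on Wednesday but 7.60 M⁻¹ min⁻¹ on Monday.

Going round again, the impurity charge is taken off the catalyst first. The figures become 7.54 M⁻¹ min⁻¹, 7.58 M⁻¹ min⁻¹ and 7.93 M⁻¹ min⁻¹. Their mean is the specific rate, 7.68 M⁻¹ min⁻¹: the first-order rate of substrate loss per unit of catalyst left after the impurity's equivalent is subtracted.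

One objection is that the reagent is consumed too, so the decay may not be pseudo-first-order. But Monday's rate up to 2.00 min is 0.170 min⁻¹, against 0.182 min⁻¹ up to 4.00 min, with no fall.

So this reckoning has east keeping 69.1 % of its substrate, which is more than the rest together, and west keeping 38.0 %. A second objection is that Monday's figure, from the run nearest west, lies above the mean, and it gives 36.8 % for west. With intermediate C taken at Monday's last reading, the estimate for product in west is 58.7 % by the mean and 59.9 % by Monday's figure, more than the substrate on either count.

The forecast names substrate at 69.5 % for east and product at 61.5 % for west, a product figure higher than this reckoning's, and holds that “the 0.99 mM impurity removes its equivalent of catalyst”.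

    reagent + free catalyst → catalyst intermediate A (k = 165 M⁻¹ min⁻¹)
    catalyst intermediate A ⇌ by-product + catalyst intermediate B (K = 0.330 M, k = 2.97 min⁻¹)
    substrate + catalyst intermediate B → catalyst intermediate C (k = 20.6 M⁻¹ min⁻¹)
    catalyst intermediate C ⇌ free catalyst + product (K = 0.290 M, k = 3.30 min⁻¹)
    free catalyst + impurity → spent catalyst (k = 22000 M⁻¹ min⁻¹)

East ends with substrate leading at 69.1 %, west with product at 62.6 %, so the forecast held. In east, spent catalyst stands at 11.0 % of the catalyst charged, and the subtraction took off 11.0 %; what is left of the impurity's charge, 0 %, is less than what is left of the substrate's, 69 %. Put back on east at 3.00 min, the specific rate gives 83.1 % of the substrate, and the flask holds 83.9 %.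

Read at 4.0 min, the west flask should keep 52.4 % by the specific rate. It holds 51.6 %, with substrate the leader.

Readings and results stem from a simulated flask on assumed constants; scatter was added.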